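**Retrosynthetic overview**

1. The guanine is built last: its imidazole ring is closed by Traube-type oxidative condensation of 2,5,6-triaminopyrimidin-4(3H)-one with a ring-A salicylaldehyde, made by ortho-formylation of the ring-A phenol.
2. The piperazine (N1, C2 carrying the ring-B benzyl, C3H2, N4, C5 carrying the ring-A benzyl, C6H2) is disconnected at C2–C3 and N4–C5. This leads back to a 14-membered macrocycle in which C3 is a carboxamide carbon attached to C5 and the ring-B benzylic carbon is a ketone.
3. Enabling feature: C5 is a CH carrying N4, so N4 can arrive by a stereoretentive 1,2-shift of C5 from the C3 carboxamide carbon (Lossen). C2 lies next to the ring-B benzylic carbon, so a ketone there makes C2 an enolate donor toward the resulting isocyanate carbon. The diaryl ether (ring A meta, ring B para) already holds C2 and C5 in a 14-membered ring that allows only the cis-(2S,5S) closure.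
4. The same ketone activates the para C–F bond of ring B, so the 14-membered ring is closed beforehand by intramolecular SNAr of the ring-A phenoxide. The acyclic precursor is a β-amino acid whose single stereocenter comes from an Evans alkylation of a β-alanine imide with a ring-A benzyl bromide.
5. Ring order: rings A and B (purchased) → 14-membered diaryl-ether ring → piperazinone, then piperazine → imidazole ring of the purine on a purchased pyrimidine.

Key step: step 10

Remark: the piperazine numbering of line 2 is used throughout; (2S,5S) is the cis-2,5-disubstituted piperazine, and the guanine is drawn in the tautomer of the given SMILES.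
Remark: compound 23 is assumed to be used as its commercial sulfate, neutralized in the flask with NaOAc.

**Route**

Step 1
Reactants: 1 (3-(benzyloxy)-4-methoxyphenyl)methanol
Product: 2 2-(benzyloxy)-4-(bromomethyl)-1-methoxybenzene
Conditions: PBr3 (0.4 equiv), CH2Cl2, 0 °C
Reagents that add atoms: phosphorus tribromide, BrP(Br)Br
Why: An electron-rich benzylic alcohol is converted to the bromide by PBr3 (SN2 on the bromophosphite), and the aryl benzyl and methyl ethers are inert at 0 °C.

Step 2
Reactants: 3 3-[benzyl(tert-butoxycarbonyl)amino]propanoic acid, 4 (4S)-4-benzyl-1,3-oxazolidin-2-one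
Product: 6 tert-butyl benzyl{3-[(4S)-4-benzyl-2-oxo-1,3-oxazolidin-3-yl]-3-oxopropyl}carbamate, via mixed pivalic anhydride 5 (not isolated)
Conditions: t-BuCOCl, Et3N, THF, −20 °C; then 4, LiCl, −20 °C to rt
Reagents that add atoms: none
Why: N-Acylation of the oxazolidinone through the mixed pivalic anhydride with LiCl/Et3N is the standard mild entry to Evans imides and needs no strong base next to the carbamate.

Step 3
Reactants: 6 imide, 2 benzylic bromide
Product: 7 tert-butyl benzyl{(2S)-2-[3-(benzyloxy)-4-methoxybenzyl]-3-[(4S)-4-benzyl-2-oxo-1,3-oxazolidin-3-yl]-3-oxopropyl}carbamate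
Conditions: NaN(SiMe3)2, THF, −78 °C; then 2, −78 to −40 °C
Reagents that add atoms: none
Why: Evans asymmetric alkylation, in which the chelated (Z)-sodium enolate is attacked by the benzylic bromide on the face opposite the C4 benzyl group of the (S)-auxiliary, should set the (S) stereocenter (the future piperazine C5), the low temperature suppressing E1cB loss of the β-carbamate nitrogen.

Step 4
Reactants: 7 alkylated imide
Product: 8 methyl (2S)-3-[benzyl(tert-butoxycarbonyl)amino]-2-[3-(benzyloxy)-4-methoxybenzyl]propanoate
Conditions: MeMgBr, MeOH, CH2Cl2, 0 °C (MeOMgBr formed in the flask)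
Reagents that add atoms: methanol, CO
Why: Magnesium methoxide transesterifies the exocyclic imide carbonyl selectively, releasing the recoverable auxiliary without epimerizing the α-stereocenter or cleaving the Boc group.

Step 5
Reactants: 8 methyl ester
Product: 9 methyl (2S)-3-(benzylamino)-2-(3-hydroxy-4-methoxybenzyl)propanoate
Conditions: CF3CO2H, pentamethylbenzene, CH2Cl2, rt
Reagents that add atoms: none
Why: Acidolysis removes the Boc group and, with pentamethylbenzene as benzyl-cation scavenger, the electron-rich aryl benzyl ether, whereas the N-benzyl ammonium, the methyl ether and the ester are stable to acid.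

Step 6
Reactants: 9 amino phenol, 10 2-bromo-1-(4-fluorophenyl)ethan-1-one
Product: 11 methyl (2S)-3-{benzyl[2-(4-fluorophenyl)-2-oxoethyl]amino}-2-(3-hydroxy-4-methoxybenzyl)propanoate
Conditions: NaHCO3, MeCN, 0 °C to rt
Reagents that add atoms: none
Why: SN2 N-alkylation of the secondary amine by the α-bromo ketone should be chemoselective because the phenol is not ionized by bicarbonate, and the tertiary α-amino ketone formed cannot self-condense.

Step 7
Reactants: 11 amino ketone ester
Product: 12 (2S)-3-{benzyl[2-(4-fluorophenyl)-2-oxoethyl]amino}-2-(3-hydroxy-4-methoxybenzyl)propanoic acid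
Conditions: LiOH, THF/H2O, 0 °C; then HCl to pH 6
Reagents that add atoms: water (as hydroxide), O
Why: Saponification at 0 °C leaves the aryl fluoride and the ketone untouched, and the carboxylate protects the adjacent stereocenter from enolization in the basic step that follows.

Step 8
Reactants: 12 seco acid
Product: 13 14-membered macrocyclic keto acid: ring B (1,4-linked)–C(=O)–CH2–N(benzyl)–CH2–CH(CO2H)–CH2–ring A (1,3-linked, 4-OMe)–O–, (S) at the CH(CO2H) carbon
Conditions: K2CO3, DMSO (0.003 M), 90 °C, Ar
Reagents that add atoms: none
Why: Intramolecular SNAr diaryl-ether formation, in which the ring-A phenoxide displaces the fluoride activated by the para ketone of ring B, should close the 14-membered ring under high dilution while the ring is still flexible (no piperazine bridge yet).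

Step 9
Reactants: 13 macrocyclic acid, 14 O-pivaloylhydroxylamine trifluoromethanesulfonate
Product: 15 N-(pivaloyloxy)carboxamide of 13
Conditions: EDC·HCl, HOAt (cat.), N-methylmorpholine, CH2Cl2, 0 °C to rt
Reagents that add atoms: none
Why: Carbodiimide coupling with O-pivaloylhydroxylamine installs the Lossen precursor (and the future N4) without exposing the ketone to free hydroxylamine, and the weakly basic medium should not trigger the rearrangement at rt.

Step 10
Reactants: 15 N-(pivaloyloxy)carboxamide
Product: 17 bridged keto lactam: (2S,5S)-N1-benzyl piperazin-3-one of the target core with the ring-B benzylic carbon as ketone and ring A as 4-OMe, via macrocyclic isocyanate 16 (not isolated)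
Conditions: Cs2CO3 (3 equiv), MeCN (0.01 M), 60 °C
Reagents that add atoms: none
Why: Proposed new method: Cs2CO3 deprotonates the N–H of the N-pivaloyloxy amide, and the anion undergoes Lossen rearrangement in which the future C5 migrates from the carboxamide carbon to nitrogen with loss of pivalate, so the N4–C5 bond forms with retention of the (S) configuration set in step 3 and isocyanate 16 results; the same base forms the enolate of the aryl ketone, whose only enolizable carbon (future C2) adds to the isocyanate carbon (future C3) to make the C2–C3 bond and the lactam. The closest known reaction types are the Lossen or Curtius rearrangement with capture of the isocyanate by an internal nucleophile and the C-carbamoylation of ketone enolates by isocyanates to β-keto amides; what is new is their combination as a piperazinone-forming closure across a macrocycle. The six-membered ring closes by 6-exo-dig attack of the enolate carbon on the digonal isocyanate carbon (the C=O π bond that is broken stays outside the new ring), and since C2–N1–C6–C5 already lie in the 14-membered ring this annulation gives the bridged bicycle of the target directly. The new stereocenter C2 is controlled by the diaryl-ether tether, because only the isomer with the ring-B acyl group and the ring-A benzyl group cis on the piperazinone can exist in the bicycle, and C2 remains epimerizable as part of a β-keto amide so that a kinetic error can correct itself. The step needs C- over O-acylation and intra- over intermolecular capture: the first is secured by ring size (six-membered through carbon, eight-membered through oxygen), the second by dilution and by the absence of any other N–H or O–H nucleophile (N1 is tertiary and the ring-A oxygen atoms are ethers).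

Step 11
Reactants: 17 bridged keto lactam
Product: 18 (2S,5S) macrocyclic piperazin-3-one: N1–H, N4–H lactam, ring-B benzylic CH2, ring A 4-OMe
Conditions: H2 (4 bar), Pd/C, AcOH, HClO4 (cat.), 50 °C
Reagents that add atoms: none
Why: Acid-promoted catalytic hydrogenolysis should reduce the aryl ketone through the benzylic carbinol to CH2 (C–O cleavage assisted by the para aryloxy group) and remove the N-benzyl group in the same operation, the C2 configuration being held by the bicycle.

Step 12
Reactants: 18 lactam
Product: 19 (2S,5S) macrocyclic piperazine with ring A as 4-OMe (O-methyl ether of 20)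
Conditions: BH3·THF, THF, reflux; then MeOH, HCl, reflux
Reagents that add atoms: none
Why: Borane reduction of the secondary lactam converts C3 to CH2 without touching the diaryl ether or either stereocenter.

Step 13
Reactants: 19 methyl ether
Product: 20 (2S,5S) macrocyclic piperazine phenol (constitution of piperazinomycin)
Conditions: BBr3, CH2Cl2, −78 to 0 °C; then MeOH, NaHCO3
Reagents that add atoms: none
Why: Lewis-acid demethylation cleaves the aryl methyl ether selectively, since the diaryl ether is not cleaved by BBr3 at this temperature and the amines are only complexed.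

Step 14
Reactants: 20 piperazine phenol
Product: 21 N1,N4-di-Boc derivative of 20
Conditions: Boc2O (2.2 equiv), Et3N, THF/MeOH, rt; K2CO3/MeOH work-up
Reagents that add atoms: di-tert-butyl dicarbonate, CC(C)(C)OC(=O)OC(=O)OC(C)(C)C
Why: The two secondary amines are carbamoylated much faster than the phenol, and any aryl carbonate formed is cleaved in the mildly basic methanolic work-up.

Step 15
Reactants: 21 di-Boc phenol
Product: 22 ring-A salicylaldehyde of 21 (CHO ortho to the OH)
Conditions: MgCl2, Et3N, (CH2O)n, MeCN, 80 °C
Reagents that add atoms: paraformaldehyde (formaldehyde), C=O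
Why: Casnati–Skattebøl ortho-formylation through the magnesium phenoxide delivers formaldehyde only ortho to a phenol, and ring A has a single free ortho position (the other carries the diaryl ether, para carries the benzylic carbon) while ring B has no phenol.

Step 16
Reactants: 22 salicylaldehyde, 23 2,5,6-triaminopyrimidin-4(3H)-one
Product: 26 N1,N4-di-Boc guanipiperazine A, via Schiff base 24 (not isolated), via 7,8-dihydro-8-arylguanine aminal 25 (not isolated)
Conditions: 23 sulfate, NaOAc, DMSO, 60 °C; then FeCl3 (10 mol %), air, 90 °C
Reagents that add atoms: none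
Why: Traube-type purine synthesis, in which the most nucleophilic 5-amino group condenses with the aldehyde, the 6-amino group adds to the imine and aerobic dehydrogenation aromatizes the imidazole ring, creates the guanine C8–aryl bond without cross-coupling.

Step 17
Reactants: 26 di-Boc guanipiperazine A
Product: 27 guanipiperazine A
Conditions: CF3CO2H/CH2Cl2, rt; then NH3/MeOH
Reagents that add atoms: none
Why: Acidolysis of both Boc carbamates liberates the piperazine without affecting either stereocenter or the purine.

**Compound list**

1 | (3-(benzyloxy)-4-methoxyphenyl)methanol | COc1ccc(CO)cc1OCc1ccccc1 | starting material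
2 | 2-(benzyloxy)-4-(bromomethyl)-1-methoxybenzene | COc1ccc(CBr)cc1OCc1ccccc1 | intermediate
3 | 3-[benzyl(tert-butoxycarbonyl)amino]propanoic acid | OC(=O)CCN(Cc1ccccc1)C(=O)OC(C)(C)C | starting material
4 | (4S)-4-benzyl-1,3-oxazolidin-2-one | O=C1N[C@@H](Cc2ccccc2)CO1 | starting material
5 | mixed anhydride of 3 with pivalic acid (not isolated) | CC(C)(C)C(=O)OC(=O)CCN(Cc1ccccc1)C(=O)OC(C)(C)C | intermediate
6 | tert-butyl benzyl{3-[(4S)-4-benzyl-2-oxo-1,3-oxazolidin-3-yl]-3-oxopropyl}carbamate | O=C1OC[C@H](Cc2ccccc2)N1C(=O)CCN(Cc1ccccc1)C(=O)OC(C)(C)C | intermediate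
7 | tert-butyl benzyl{(2S)-2-[3-(benzyloxy)-4-methoxybenzyl]-3-[(4S)-4-benzyl-2-oxo-1,3-oxazolidin-3-yl]-3-oxopropyl}carbamate | O=C1OC[C@H](Cc2ccccc2)N1C(=O)[C@@H](Cc1ccc(OC)c(OCc2ccccc2)c1)CN(Cc1ccccc1)C(=O)OC(C)(C)C | intermediate
8 | methyl (2S)-3-[benzyl(tert-butoxycarbonyl)amino]-2-[3-(benzyloxy)-4-methoxybenzyl]propanoate | COC(=O)[C@@H](Cc1ccc(OC)c(OCc2ccccc2)c1)CN(Cc1ccccc1)C(=O)OC(C)(C)C | intermediate
9 | methyl (2S)-3-(benzylamino)-2-(3-hydroxy-4-methoxybenzyl)propanoate | COC(=O)[C@@H](Cc1ccc(OC)c(O)c1)CNCc1ccccc1 | intermediate
10 | 2-bromo-1-(4-fluorophenyl)ethan-1-one | O=C(CBr)c1ccc(F)cc1 | starting material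
11 | methyl (2S)-3-{benzyl[2-(4-fluorophenyl)-2-oxoethyl]amino}-2-(3-hydroxy-4-methoxybenzyl)propanoate | COC(=O)[C@@H](Cc1ccc(OC)c(O)c1)CN(Cc1ccccc1)CC(=O)c1ccc(F)cc1 | intermediate
12 | (2S)-3-{benzyl[2-(4-fluorophenyl)-2-oxoethyl]amino}-2-(3-hydroxy-4-methoxybenzyl)propanoic acid | OC(=O)[C@@H](Cc1ccc(OC)c(O)c1)CN(Cc1ccccc1)CC(=O)c1ccc(F)cc1 | intermediate
13 | 14-membered macrocyclic keto acid (diaryl ether, N-benzyl, (S) at the CH(CO2H) carbon) | OC(=O)[C@@H]1CN(Cc2ccccc2)CC(=O)c2ccc(Oc3cc(C1)ccc3OC)cc2 | intermediate
14 | O-pivaloylhydroxylamine trifluoromethanesulfonate | CC(C)(C)C(=O)ON.OS(=O)(=O)C(F)(F)F | starting material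
15 | N-(pivaloyloxy)carboxamide of 13 | CC(C)(C)C(=O)ONC(=O)[C@@H]1CN(Cc2ccccc2)CC(=O)c2ccc(Oc3cc(C1)ccc3OC)cc2 | intermediate
16 | macrocyclic isocyanate (not isolated) | O=C=N[C@@H]1CN(Cc2ccccc2)CC(=O)c2ccc(Oc3cc(C1)ccc3OC)cc2 | intermediate
17 | bridged keto lactam, (2S,5S), N1-benzyl, C3=O, ring-B benzylic C=O | COc1ccc2cc1Oc1ccc(cc1)C(=O)[C@H]1C(=O)N[C@H](CN1Cc1ccccc1)C2 | intermediate
18 | (2S,5S) macrocyclic piperazin-3-one, ring A 4-OMe | COc1ccc2cc1Oc1ccc(cc1)C[C@H]1C(=O)N[C@H](CN1)C2 | intermediate
19 | (2S,5S) macrocyclic piperazine, ring A 4-OMe | COc1ccc2cc1Oc1ccc(cc1)C[C@H]1CN[C@H](CN1)C2 | intermediate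
20 | (2S,5S) macrocyclic piperazine phenol (constitution of piperazinomycin) | Oc1ccc2cc1Oc1ccc(cc1)C[C@H]1CN[C@H](CN1)C2 | intermediate
21 | N1,N4-di-Boc derivative of 20 | Oc1ccc2cc1Oc1ccc(cc1)C[C@H]1CN(C(=O)OC(C)(C)C)[C@H](CN1C(=O)OC(C)(C)C)C2 | intermediate
22 | ring-A salicylaldehyde of 21 | Oc1c(C=O)cc2cc1Oc1ccc(cc1)C[C@H]1CN(C(=O)OC(C)(C)C)[C@H](CN1C(=O)OC(C)(C)C)C2 | intermediate
23 | 2,5,6-triaminopyrimidin-4(3H)-one | Nc1nc(N)c(N)c(=O)[nH]1 | starting material
24 | Schiff base of 22 with the 5-amino group of 23 (not isolated) | Nc1nc(N)c(N=Cc2cc3cc(Oc4ccc(cc4)C[C@H]4CN(C(=O)OC(C)(C)C)[C@H](CN4C(=O)OC(C)(C)C)C3)c2O)c(=O)[nH]1 | intermediate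
25 | 7,8-dihydro-8-arylguanine aminal formed from 24 by addition of the 6-amino group to the imine carbon (not isolated; the new C8 center is undefined and is lost on dehydrogenation) | Nc1nc2NC(c3cc4cc(c3O)Oc3ccc(cc3)C[C@H]3CN(C(=O)OC(C)(C)C)[C@H](CN3C(=O)OC(C)(C)C)C4)Nc2c(=O)[nH]1 | intermediate
26 | N1,N4-di-Boc guanipiperazine A | Nc1nc2nc(-c3cc4cc(c3O)Oc3ccc(cc3)C[C@H]3CN(C(=O)OC(C)(C)C)[C@H](CN3C(=O)OC(C)(C)C)C4)[nH]c2c(=O)[nH]1 | intermediate
27 | guanipiperazine A | Nc1nc2nc(-c3cc4cc(c3O)Oc3ccc(cc3)C[C@H]3CN[C@H](CN3)C4)[nH]c2c(=O)[nH]1 | target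

**Step count and risks**

Total step count: 17. Longest linear sequence: 16 steps (steps 2 to 17; step 1 feeds step 3).

Steps most likely to fail:

Step 10 (Proposed new method). The enolate may fail to reach the isocyanate carbon across the strained ring, so that the isocyanate is consumed by intermolecular capture or hydrolysis instead of closing the lactam. The fallback sets out from 13. A Curtius rearrangement (diphenylphosphoryl azide, Et3N, toluene, 80 °C) in the presence of benzyl alcohol should give, through the same isocyanate 16, benzyl carbamate F1 with the N4–C5 bond formed with retention. Paraformaldehyde and CF3CO2H should then generate the N-acyliminium ion on N4, which the ketone enol at C2 captures in an intramolecular Mannich-type amidoalkylation to give N4-Cbz keto piperazine F2. Hydrogenolysis (H2, Pd/C, AcOH, cat. HClO4) removes the Cbz group, the N-benzyl group and the ketone oxygen, and the route is rejoined at 19.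

Step 8. SNAr at a fluoride activated only by a para ketone may be slow, which would let intermolecular etherification (oligomerization) and base-mediated degradation of the α-amino ketone compete with ring closure. The fallback sets out from 9. N-Alkylation with 2-bromo-1-(4-bromophenyl)ethan-1-one (NaHCO3, MeCN) gives aryl bromide ester F3, and saponification (LiOH, THF/H2O) gives aryl bromide acid F4. An intramolecular Ullmann diaryl-ether coupling (CuI, N,N-dimethylglycine, Cs2CO3, 1,4-dioxane, 100 °C, 0.003 M) closes the same ring, and the route is rejoined at 13.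

Step 11. Hydrogenolysis of the benzylic C–O bond next to the protonated amine may stall at the carbinol, or the strained cyclophane may be over-reduced. The fallback sets out from 17. Ethane-1,2-dithiol and BF3·OEt2 convert the ketone to dithiolane F5. Raney Ni in EtOH (Mozingo desulfurization) gives N-benzyl lactam F6 without any cationic intermediate. Neutral hydrogenolysis (H2, Pd(OH)2/C, MeOH) removes the N-benzyl group, and the route is rejoined at 18.

Further compounds
F1 | step 10 | benzyl carbamate of the macrocyclic amine (N4-Cbz on the (S) carbon, ketone and N-benzyl retained) | O=C(OCc1ccccc1)N[C@@H]1CN(Cc2ccccc2)CC(=O)c2ccc(Oc3cc(C1)ccc3OC)cc2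
F2 | step 10 | (2R,5S) bridged N4-Cbz N1-benzyl piperazine with the ring-B benzylic carbon as ketone | COc1ccc2cc1Oc1ccc(cc1)C(=O)[C@H]1CN(C(=O)OCc3ccccc3)[C@H](CN1Cc1ccccc1)C2
F3 | step 8 | methyl (2S)-3-{benzyl[2-(4-bromophenyl)-2-oxoethyl]amino}-2-(3-hydroxy-4-methoxybenzyl)propanoate | COC(=O)[C@@H](Cc1ccc(OC)c(O)c1)CN(Cc1ccccc1)CC(=O)c1ccc(Br)cc1
F4 | step 8 | (2S)-3-{benzyl[2-(4-bromophenyl)-2-oxoethyl]amino}-2-(3-hydroxy-4-methoxybenzyl)propanoic acid | OC(=O)[C@@H](Cc1ccc(OC)c(O)c1)CN(Cc1ccccc1)CC(=O)c1ccc(Br)cc1
F5 | step 11 | 1,3-dithiolane of the ketone of 17 | COc1ccc2cc1Oc1ccc(cc1)C1(SCCS1)[C@H]1C(=O)N[C@H](CN1Cc1ccccc1)C2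
F6 | step 11 | (2S,5S) N1-benzyl macrocyclic piperazin-3-one (N-benzyl derivative of 18) | COc1ccc2cc1Oc1ccc(cc1)C[C@H]1C(=O)N[C@H](CN1Cc1ccccc1)C2
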